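## Analysis of the target

The target 23 is a bicyclic diterpenoid diester of the halimane type. In diterpene numbering ring A is C1–C5 plus C10, ring B is C5–C10, the chain C11–C15 (methyl on C13) sits on C9, and C4 carries a methyl group and the methyl ester. It has four stereocentres, (4S,5R,8R,9S), and an (E)-C13=C14 olefin. The C8 and C9 methyls are cis, C5–H lies on the face of the C9 methyl (so the C4–C5 bond is equatorial on ring B and trans to the C8 methyl), and at C4 the methyl is cis to C5–H while the ester is axial. Two quaternary carbons (C4, C9) flank the ring fusion, and C4–C5–C10–C9 is a run of four contiguous substituted carbons. Sensitive points are the trisubstituted C1=C10 olefin (acid can move it to C5=C10 and erase C5), the primary allylic acetate, and the need to tell the hindered C4 ester from any other ester. The hard problems are to place the ring olefin next to the quaternary C9 without ambiguity and to relate C4 and C5 to the remote C8/C9 pair. The strategy rests on the C1=C10 olefin: C10 is a ring-B carbon and C1 ends a three-carbon arm on C4, so both can be carbonyl carbons (ring-B ketone, C1 aldehyde) and ring A can be closed by joining them reductively.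

## Retrosynthetic reasoning

**C15–O acyl bond.** The acetate of 23 is removed first, giving allylic alcohol 22. An allylic acetate would not survive hydride, enolate or acid steps, so acetylation is the last operation.

**C13=C14.** Alcohol 22 comes from diester 21, and 21 from methyl ketone 19 and phosphonate 20. Cutting the chain olefin leaves a methyl ketone, which is what a Michael addition to 5 delivers at the very start and which can travel as a ketal. The forward steps must give the (E)-olefin and reduce the new ester in the presence of the C4 ester.

**Ketal and C4–CH3.** Ketone 19 is unmasked from ketal 18, and 18 comes from 17 by C-methylation. The methyl, not the carboxyl, is cut because the ester is the enolising group. Both C4 epimers of 17 then converge on one enolate, so C4 need not be controlled earlier. The alkylation must put the methyl on the face of C5–H.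

**C1=C10 (key).** Bicyclic ester 17 is opened to keto aldehyde 16. This is the only ring olefin; an elimination or an olefin isomerisation could not tell C1=C10 from C5=C10, whereas a carbonyl–carbonyl coupling fixes the olefin between the two former carbonyl carbons. It also reduces the bicycle to a ring-B ketone carrying one side arm. The forward reaction must couple ketone and aldehyde and leave the ester and the ketal alone.

**C1 aldehyde.** The aldehyde of 16 is traced to the terminal olefin of 14. An olefin is inert to the base and organometallic steps before it and can be cleaved oxidatively without touching the ketal. An acetal-masked propanal unit was not used because its hydrolysis could not be separated from that of the ketone ketal.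

**C3–C4 bond and C5–H.** Keto ester 14 comes from alkylidene ketone 11 and Grignard reagent 12 by conjugate addition at C4. C5, α to the ketone, is then set by equilibration. C4 is left uncontrolled on purpose.

**C4=C5.** Compound 11 is the dehydrated aldol product (through 9) of ketone 7 and methyl glyoxylate 8. Ketone 7 has α-hydrogens only at C5, so regiochemistry is inherent.

**C9–C11 and the C9 centre.** Ketal 7 comes from diketone 6, made by Michael addition of silyl enol ether 4 to 5. The C8 methyl directs the incoming chain to the opposite face, which gives the cis-dimethyl arrangement.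

**C8 from the chiral pool.** Enol ether 4 derives from ketone 3, which comes from (R)-pulegone 1 through 2. The isopropylidene group of 1 blocks one α-position during methylation and is then removed by retro-aldol cleavage. The methyl-bearing carbon of 1 becomes C8 with the correct (R) configuration.

## Alternatives that were turned down

**Alternative 1: both rings from one intramolecular Diels–Alder reaction.**
- Disconnection: C3–C4 and C5–C10. The open-chain triene A2 carries a (Z)-2-methyl enoate (C4=C5) and a 2-silyloxy diene (C10=C1–C2=C3) at the ends of the C6–C9 chain and should give the bicyclic silyl enol ether A1 on heating.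
- For: two rings and the C4 and C5 centres arise in one concerted step, and C4 follows from the enoate geometry. On this point it is stronger than the two separate substrate-controlled operations used here (equilibration at C5, alkylation at C4).
- Against: the dienophile is a trisubstituted, weakly activated α-methyl enoate, so forming the quaternary C4 needs temperatures at which a 2-silyloxy diene is prone to hydrogen shifts. The adduct has its olefin at C1=C2 and an oxygen at C2 that the target lacks; C2 must be deoxygenated and the olefin then introduced at a C10–H, with nothing to tell C1=C10 from C5=C10. A2 also requires the ring of 1 to be cut open into an acyclic chain with the C8/C9 pair.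
- Comparison: it wins on bonds formed in the key step and loses that gain in the redox corrections afterwards. The carbonyl coupling leaves the olefin in place and nothing to remove.

**Alternative 2: ring B by a catalytic asymmetric Diels–Alder reaction.**
- Disconnection: C7–C8 and C9–C10. (E)-2-Methylbut-2-enal A4 and (E)-1-(trimethylsilyloxy)buta-1,3-diene A5 combine under a protonated chiral oxazaborolidine to the cyclohexene aldehyde A3.
- For: the C8/C9 pair is set in one step, their cis relationship follows from the geometry of A4, and either enantiomer is accessible. On this point it is at least as good as the chiral-pool entry, which needs five steps to reach 7.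
- Against: it solves only ring B. The formyl group must still be extended by three carbons, the C6=C7 olefin hydrogenated and C10 oxidised. The silyloxy diene is labile toward the strongly acidic catalyst. Ring A, with C4, C5 and the C1=C10 olefin, still has to be built by a closure such as the one chosen here.
- Comparison: it is a longer alternative entry to 7, not a competitor for the ring-A closure.

**Alternative 3: ring A by a lactone enolate Claisen ring contraction.**
- Disconnection: C4–C5, with a C1–O bond added back. The silyl ketene acetal of δ-lactone A7, whose carbinol carbon C1 carries the ring-B cyclohexenyl unit (C10=C5), rearranges [3,3] to the bicyclic acid A6: C4–C5 forms, C1–O breaks and the olefin moves to C1=C10.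
- For: the quaternary C4 and C5 are formed together and stereospecifically, the olefin appears at C1=C10 as reliably as in the carbonyl coupling, and the carboxyl is delivered directly. In stereocontrol at C4/C5 it is stronger than the chosen route.
- Against: that control is only as good as the configuration of C1, which must be set next to a hindered cyclohexenyl unit whose nearest stereocentre is C9 with two similar substituents. The new bond joins a fully substituted ketene acetal carbon to the ring carbon next to that quaternary centre, so the rearrangement would be slow. A7 needs a vinyl metal or triflate from the ring-B ketone, a coupling and a lactonisation, which is not shorter than the five steps from 7 to 16.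
- Comparison: the chosen route accepts weaker intrinsic control at C5 and C4, but both can be corrected (C5 is epimerisable before ring closure, C4 is set late on a convergent enolate), and only robust steps precede the coupling.

Key step: step 10

Remarks on the chemistry: diterpene numbering is used for positions throughout. Centres that are destroyed or converge later (the two new centres of 9, C4 up to step 11) are left open in the SMILES, and 2 is drawn as its major trans isomer. Lithium, magnesium and titanium-bound species (enolates, ketyls, the titanium pinacolate) are solution aggregates without a single formula; they are described in the Why lines, and only covalent intermediates carry numbers.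

## Route

Step 1
Reactants: 1 (R)-(+)-pulegone
Product: 2 (5R,6S)-5,6-dimethyl-2-(propan-2-ylidene)cyclohexan-1-one (trans-6-methylpulegone; some 6-epimer is carried along)
Conditions: LiN(i-Pr)2, THF, −78 °C; MeI, −78 → 0 °C
Reagents that add atoms: iodomethane, CI
Why: Kinetic deprotonation takes the α′-hydrogen (cross-conjugated enolate) because the other α-carbon is blocked by the isopropylidene group; the enolate is C-methylated mainly anti to the ring methyl (enolate alkylation). The new centre is provisional, since it is enolised again in steps 3 and 4.

Step 2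
Reactants: 2 (5R,6S)-5,6-dimethyl-2-(propan-2-ylidene)cyclohexan-1-one
Product: 3 (2S,3R)-2,3-dimethylcyclohexan-1-one
Conditions: conc. HCl, H2O, reflux, acetone distilled off
Reagents that add atoms: none
Why: Acid-catalysed hydration of the enone and retro-aldol cleavage remove the blocking group as acetone, the classical degradation of pulegone-type enones. The β-stereocentre is untouched and C2 settles as the trans epimer.

Step 3
Reactants: 3 (2S,3R)-2,3-dimethylcyclohexan-1-one
Product: 4 trimethyl{[(3R)-2,3-dimethylcyclohex-1-en-1-yl]oxy}silane
Conditions: Me3SiCl, NaI, Et3N, MeCN, 25 °C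
Reagents that add atoms: chlorotrimethylsilane, C[Si](C)(C)Cl
Why: Silylation under equilibrating conditions (Me3SiI formed in the flask, amine base) favours the more substituted, tetrasubstituted silyl enol ether; the minor regioisomer is removed by distillation (thermodynamic silyl enol ether formation).

Step 4
Reactants: 4 trimethyl{[(3R)-2,3-dimethylcyclohex-1-en-1-yl]oxy}silane; 5 methyl vinyl ketone (but-3-en-2-one)
Product: 6 (2S,3R)-2,3-dimethyl-2-(3-oxobutyl)cyclohexan-1-one
Conditions: BF3·OEt2, i-PrOH, CH2Cl2, −78 °C
Reagents that add atoms: none
Why: Mukaiyama–Michael addition: the BF3-activated enone is attacked by C2 of the enol ether and the alcohol takes up the silyl group, so the 1,5-diketone is released without aldol closure. In 4 the C3 methyl is pseudoaxial to avoid A(1,2) strain with the C2 methyl and the acceptor enters anti to it, which sets the quaternary centre (C9) with the chain trans to the secondary methyl and the two methyls cis.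

Step 5
Reactants: 6 (2S,3R)-2,3-dimethyl-2-(3-oxobutyl)cyclohexan-1-one
Product: 7 (2S,3R)-2,3-dimethyl-2-[2-(2-methyl-1,3-dioxolan-2-yl)ethyl]cyclohexan-1-one
Conditions: Me3SiOCH2CH2OSiMe3, Me3SiOTf (cat.), CH2Cl2, −78 °C
Reagents that add atoms: 1,2-bis(trimethylsilyloxy)ethane, C[Si](C)(C)OCCO[Si](C)(C)C
Why: Ketalisation with the bis-silylated diol under silyl triflate catalysis reacts only with the unhindered methyl ketone at −78 °C; the ring ketone next to the quaternary carbon is left, and no protic acid is present that could start an aldol cyclisation of the 1,5-diketone.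

Step 6
Reactants: 7 (2S,3R)-2,3-dimethyl-2-[2-(2-methyl-1,3-dioxolan-2-yl)ethyl]cyclohexan-1-one; 8 methyl glyoxylate (methyl 2-oxoacetate, freshly cracked monomer)
Product: 9 methyl 2-hydroxy-2-[(3S,4R)-3,4-dimethyl-3-[2-(2-methyl-1,3-dioxolan-2-yl)ethyl]-2-oxocyclohexyl]acetate (mixture at the two new centres)
Conditions: LiN(i-Pr)2, THF, −78 °C; 8; AcOH, −78 °C
Reagents that add atoms: none
Why: The ketone has α-hydrogens at C5 only, so a single lithium enolate forms and adds to the very electrophilic aldehyde (directed aldol addition); the cold acetic acid quench avoids retro-aldol. Both new centres are removed in step 7.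

Step 7
Reactants: 9 methyl 2-hydroxy-2-[(3S,4R)-3,4-dimethyl-3-[2-(2-methyl-1,3-dioxolan-2-yl)ethyl]-2-oxocyclohexyl]acetate
Product: 11 methyl (2E)-2-[(3S,4R)-3,4-dimethyl-3-[2-(2-methyl-1,3-dioxolan-2-yl)ethyl]-2-oxocyclohexylidene]acetate, via mesylate 10 (not isolated)
Conditions: MsCl, Et3N, CH2Cl2, 0 → 25 °C
Reagents that add atoms: none
Why: Mesylation of the secondary alcohol and E1cB elimination through the ketone enolate give the conjugated alkylidene ketone, expected as the (E)-isomer with the ester turned away from the carbonyl. The geometry has no consequence for step 8.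

Step 8
Reactants: 11 methyl (2E)-2-[(3S,4R)-3,4-dimethyl-3-[2-(2-methyl-1,3-dioxolan-2-yl)ethyl]-2-oxocyclohexylidene]acetate; 12 but-3-en-1-ylmagnesium bromide (solution in THF)
Product: 14 methyl 2-[(1S,3S,4R)-3,4-dimethyl-3-[2-(2-methyl-1,3-dioxolan-2-yl)ethyl]-2-oxocyclohexyl]hex-5-enoate (both C4 epimers), via kinetic keto ester mixture 13 (not isolated)
Conditions: CuBr·SMe2 (10 mol %), THF, −78 °C; H2O; then NaOMe (0.2 equiv), MeOH, 25 °C; C5 epimers separated, the minor one returned to the NaOMe equilibration
Reagents that add atoms: none
Why: Copper-catalysed conjugate addition: the organocopper adds at C4, which is β to the ketone (the stronger acceptor) and the less substituted end of the ene-dicarbonyl, and protonation of the ketone enolate gives 13 as a mixture at C4 and C5. Methoxide then equilibrates C5: the epimer with the arm trans to the C8 methyl can place arm, C8 methyl and C9 chain equatorial with only the C9 methyl axial, whereas the other epimer needs the inverted chair with the C8 methyl and C9 chain axial. A count of gauche and syn-axial contacts puts this preference well below 1 kcal/mol, so 14 should be the major but not the sole epimer, which is why the minor one is recycled; C4 stays uncontrolled until step 11.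

Step 9
Reactants: 14 methyl 2-[(1S,3S,4R)-3,4-dimethyl-3-[2-(2-methyl-1,3-dioxolan-2-yl)ethyl]-2-oxocyclohexyl]hex-5-enoate
Product: 16 methyl 2-[(1S,3S,4R)-3,4-dimethyl-3-[2-(2-methyl-1,3-dioxolan-2-yl)ethyl]-2-oxocyclohexyl]-5-oxopentanoate (both C4 epimers), via ozonide 15 (not isolated)
Conditions: O3, CH2Cl2, −78 °C; PPh3, −78 → 25 °C
Reagents that add atoms: ozone, [O-][O+]=O
Why: Ozonolysis of the only olefin with reductive work-up gives the C1 aldehyde; ketone, ester and the dioxolane (no acetal C–H) are inert, and the neutral conditions leave C5 untouched. 16 is used at once because a keto aldehyde of this kind can close by aldol reaction.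

Step 10
Reactants: 16 methyl 2-[(1S,3S,4R)-3,4-dimethyl-3-[2-(2-methyl-1,3-dioxolan-2-yl)ethyl]-2-oxocyclohexyl]-5-oxopentanoate
Product: 17 methyl (5S,6R,8aS)-5,6-dimethyl-5-[2-(2-methyl-1,3-dioxolan-2-yl)ethyl]-1,2,3,5,6,7,8,8a-octahydronaphthalene-1-carboxylate (both C4 epimers; olefin at C1=C10 in diterpene numbering)
Conditions: TiCl3(DME)1.5, Zn–Cu couple, DME, reflux; 16 added over about 30 h by syringe pump at high dilution, then further reflux
Reagents that add atoms: none
Why: The zinc–copper couple reduces TiCl3(DME)1.5 to low-valent titanium, which transfers single electrons to the aldehyde and the ketone; the two ketyls pair on titanium to the C1–C10 pinacolate, and at reflux both C–O bonds are cleaved to give the olefin and titanium oxide (McMurry coupling; the closest known type is the intramolecular coupling of keto aldehydes to cycloalkenes). Ring A closes as a six-membered carbocycle by joining the two carbonyl carbons of the 1,6-dicarbonyl chain C10–C5–C4–C3–C2–C1, and slow addition at high dilution keeps the coupling intramolecular. No stereocentre is formed; C5, C8 and C9 are spectators, and C5 is not exposed to base. The step needs chemoselectivity for aldehyde and ketone over ester and ketal: ketyl formation from the two carbonyls is much faster than ester reduction, and the aldehyde ketyl finds the ketone in a six-membered closure. It also needs the olefin at C1=C10 only, which is inherent because the double bond is formed between the two former carbonyl carbons and cannot appear at C5=C10. Because the ketone is flanked by the quaternary C9 and the branched C5, prolonged reflux is planned for deoxygenation of the pinacolate.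

Step 11
Reactants: 17 methyl (5S,6R,8aS)-5,6-dimethyl-5-[2-(2-methyl-1,3-dioxolan-2-yl)ethyl]-1,2,3,5,6,7,8,8a-octahydronaphthalene-1-carboxylate
Product: 18 methyl (1S,5S,6R,8aR)-1,5,6-trimethyl-5-[2-(2-methyl-1,3-dioxolan-2-yl)ethyl]-1,2,3,5,6,7,8,8a-octahydronaphthalene-1-carboxylate
Conditions: LiN(i-Pr)2, THF, −78 °C; MeI, DMPU, −78 → 0 °C
Reagents that add atoms: iodomethane, CI
Why: Both C4 epimers of 17 give the same ester enolate; the electrophile should enter along the equatorial trajectory on the face of ring A that carries the axial C5–H, anti to the C5–C6 bond, which A(1,3) strain with the enolate oxygens pushes toward the other face (enolate C-alkylation). This gives the equatorial methyl and axial ester (C4 S), the usual outcome for C4 ester enolates of decalins with an axial C5–H.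

Step 12
Reactants: 18 methyl (1S,5S,6R,8aR)-1,5,6-trimethyl-5-[2-(2-methyl-1,3-dioxolan-2-yl)ethyl]-1,2,3,5,6,7,8,8a-octahydronaphthalene-1-carboxylate
Product: 19 methyl (1S,5S,6R,8aR)-1,5,6-trimethyl-5-(3-oxobutyl)-1,2,3,5,6,7,8,8a-octahydronaphthalene-1-carboxylate
Conditions: 1 M HCl, THF, 25 °C
Reagents that add atoms: water, O
Why: Acid-catalysed hydrolysis of the dioxolane releases the methyl ketone; dilute acid at room temperature should not protonate the trisubstituted olefin, and the tertiary axial ester is inert.

Step 13
Reactants: 19 methyl (1S,5S,6R,8aR)-1,5,6-trimethyl-5-(3-oxobutyl)-1,2,3,5,6,7,8,8a-octahydronaphthalene-1-carboxylate; 20 triethyl phosphonoacetate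
Product: 21 methyl (1S,5S,6R,8aR)-5-[(3E)-5-ethoxy-3-methyl-5-oxopent-3-en-1-yl]-1,5,6-trimethyl-1,2,3,5,6,7,8,8a-octahydronaphthalene-1-carboxylate
Conditions: NaH, THF, 0 → 65 °C
Reagents that add atoms: none
Why: Horner–Wadsworth–Emmons olefination of the methyl ketone; the stabilised phosphonate anion should give mainly the (E)-enoate (larger chain trans to the ester), and the minor (Z)-isomer is removed by chromatography here or after step 14. The C4 ester has no α-hydrogen and is too hindered to be attacked.

Step 14
Reactants: 21 methyl (1S,5S,6R,8aR)-5-[(3E)-5-ethoxy-3-methyl-5-oxopent-3-en-1-yl]-1,5,6-trimethyl-1,2,3,5,6,7,8,8a-octahydronaphthalene-1-carboxylate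
Product: 22 methyl (1S,5S,6R,8aR)-5-[(3E)-5-hydroxy-3-methylpent-3-en-1-yl]-1,5,6-trimethyl-1,2,3,5,6,7,8,8a-octahydronaphthalene-1-carboxylate
Conditions: i-Bu2AlH (2.2 equiv), CH2Cl2, −78 °C; aq. KNaC4H4O6
Reagents that add atoms: none
Why: At −78 °C the aluminium hydride reduces the unhindered conjugated ethyl ester to the allylic alcohol (1,2-reduction), while the neopentyl, axial C4 methyl ester should be too hindered to react at that temperature.

Step 15
Reactants: 22 methyl (1S,5S,6R,8aR)-5-[(3E)-5-hydroxy-3-methylpent-3-en-1-yl]-1,5,6-trimethyl-1,2,3,5,6,7,8,8a-octahydronaphthalene-1-carboxylate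
Product: 23 methyl (1S,5S,6R,8aR)-5-[(3E)-5-acetoxy-3-methylpent-3-en-1-yl]-1,5,6-trimethyl-1,2,3,5,6,7,8,8a-octahydronaphthalene-1-carboxylate (target)
Conditions: Ac2O, pyridine, DMAP (cat.), CH2Cl2, 25 °C
Reagents that add atoms: acetic anhydride, CC(=O)OC(C)=O
Why: DMAP-catalysed O-acylation of the primary allylic alcohol gives the acetate under non-acidic conditions that move neither olefin.

## Compound list

1 | (R)-(+)-pulegone | C[C@@H]1CCC(=C(C)C)C(=O)C1 | starting material
2 | (5R,6S)-5,6-dimethyl-2-(propan-2-ylidene)cyclohexan-1-one | C[C@@H]1C(=O)C(=C(C)C)CC[C@H]1C | intermediate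
3 | (2S,3R)-2,3-dimethylcyclohexan-1-one | C[C@@H]1C(=O)CCC[C@H]1C | intermediate
4 | trimethyl{[(3R)-2,3-dimethylcyclohex-1-en-1-yl]oxy}silane | CC1=C(O[Si](C)(C)C)CCC[C@H]1C | intermediate
5 | methyl vinyl ketone | CC(=O)C=C | starting material
6 | (2S,3R)-2,3-dimethyl-2-(3-oxobutyl)cyclohexan-1-one | O=C1CCC[C@@H](C)[C@]1(C)CCC(C)=O | intermediate
7 | (2S,3R)-2,3-dimethyl-2-[2-(2-methyl-1,3-dioxolan-2-yl)ethyl]cyclohexan-1-one | O=C1CCC[C@@H](C)[C@]1(C)CCC2(C)OCCO2 | intermediate
8 | methyl glyoxylate | COC(=O)C=O | starting material
9 | methyl 2-hydroxy-2-[(3S,4R)-3,4-dimethyl-3-[2-(2-methyl-1,3-dioxolan-2-yl)ethyl]-2-oxocyclohexyl]acetate (mixture at the two new centres) | COC(=O)C(O)C1CC[C@@H](C)[C@](C)(CCC2(C)OCCO2)C1=O | intermediate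
10 | methanesulfonate of 9 | COC(=O)C(OS(C)(=O)=O)C1CC[C@@H](C)[C@](C)(CCC2(C)OCCO2)C1=O | intermediate (not isolated)
11 | methyl (2E)-2-[(3S,4R)-3,4-dimethyl-3-[2-(2-methyl-1,3-dioxolan-2-yl)ethyl]-2-oxocyclohexylidene]acetate | COC(=O)/C=C1\CC[C@@H](C)[C@](C)(CCC2(C)OCCO2)C1=O | intermediate
12 | but-3-en-1-ylmagnesium bromide | C=CCC[Mg]Br | starting material
13 | methyl 2-[(3S,4R)-3,4-dimethyl-3-[2-(2-methyl-1,3-dioxolan-2-yl)ethyl]-2-oxocyclohexyl]hex-5-enoate (mixture at C4 and C5) | COC(=O)C(CCC=C)C1CC[C@@H](C)[C@](C)(CCC2(C)OCCO2)C1=O | intermediate (not isolated)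
14 | methyl 2-[(1S,3S,4R)-3,4-dimethyl-3-[2-(2-methyl-1,3-dioxolan-2-yl)ethyl]-2-oxocyclohexyl]hex-5-enoate (both C4 epimers) | COC(=O)C(CCC=C)[C@@H]1CC[C@@H](C)[C@](C)(CCC2(C)OCCO2)C1=O | intermediate
15 | methyl 2-[(1S,3S,4R)-3,4-dimethyl-3-[2-(2-methyl-1,3-dioxolan-2-yl)ethyl]-2-oxocyclohexyl]-4-(1,2,4-trioxolan-3-yl)butanoate | COC(=O)C(CCC3OCOO3)[C@@H]1CC[C@@H](C)[C@](C)(CCC2(C)OCCO2)C1=O | intermediate (not isolated)
16 | methyl 2-[(1S,3S,4R)-3,4-dimethyl-3-[2-(2-methyl-1,3-dioxolan-2-yl)ethyl]-2-oxocyclohexyl]-5-oxopentanoate (both C4 epimers) | COC(=O)C(CCC=O)[C@@H]1CC[C@@H](C)[C@](C)(CCC2(C)OCCO2)C1=O | intermediate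
17 | methyl (5S,6R,8aS)-5,6-dimethyl-5-[2-(2-methyl-1,3-dioxolan-2-yl)ethyl]-1,2,3,5,6,7,8,8a-octahydronaphthalene-1-carboxylate (both C4 epimers) | COC(=O)C1CCC=C2[C@H]1CC[C@@H](C)[C@]2(C)CCC3(C)OCCO3 | intermediate
18 | methyl (1S,5S,6R,8aR)-1,5,6-trimethyl-5-[2-(2-methyl-1,3-dioxolan-2-yl)ethyl]-1,2,3,5,6,7,8,8a-octahydronaphthalene-1-carboxylate | COC(=O)[C@@]1(C)CCC=C2[C@H]1CC[C@@H](C)[C@]2(C)CCC3(C)OCCO3 | intermediate
19 | methyl (1S,5S,6R,8aR)-1,5,6-trimethyl-5-(3-oxobutyl)-1,2,3,5,6,7,8,8a-octahydronaphthalene-1-carboxylate | COC(=O)[C@@]1(C)CCC=C2[C@H]1CC[C@@H](C)[C@]2(C)CCC(C)=O | intermediate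
20 | triethyl phosphonoacetate | CCOC(=O)CP(=O)(OCC)OCC | starting material
21 | methyl (1S,5S,6R,8aR)-5-[(3E)-5-ethoxy-3-methyl-5-oxopent-3-en-1-yl]-1,5,6-trimethyl-1,2,3,5,6,7,8,8a-octahydronaphthalene-1-carboxylate | COC(=O)[C@@]1(C)CCC=C2[C@H]1CC[C@@H](C)[C@]2(C)CC/C(C)=C/C(=O)OCC | intermediate
22 | methyl (1S,5S,6R,8aR)-5-[(3E)-5-hydroxy-3-methylpent-3-en-1-yl]-1,5,6-trimethyl-1,2,3,5,6,7,8,8a-octahydronaphthalene-1-carboxylate | COC(=O)[C@@]1(C)CCC=C2[C@H]1CC[C@@H](C)[C@]2(C)CC/C(C)=C/CO | intermediate
23 | methyl (1S,5S,6R,8aR)-5-[(3E)-5-acetoxy-3-methylpent-3-en-1-yl]-1,5,6-trimethyl-1,2,3,5,6,7,8,8a-octahydronaphthalene-1-carboxylate (CNP0209995.1) | COC(=O)[C@@]1(C)CCC=C2[C@H]1CC[C@@H](C)[C@]2(C)CC/C(C)=C/COC(C)=O | target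

## Step count and least certain steps

Total step count: 15. Longest linear sequence: 15 steps (1 → 23); 5, 8, 12 and 20 enter as purchased reagents.

**Step 10 (key step).** The coupling may stop at the pinacol stage or be overtaken by Lewis-acid-induced aldol closure of the keto aldehyde, because the C10 carbonyl is flanked by the quaternary C9 and the branched C5 and cleavage of the tertiary C10–O bond is slow. Epimerisation at C5 on the acidic titanium and zinc salts is a second concern.
Fallback, from 16 back to 17: the same two carbons are joined in two stages. SmI2 (THF, t-BuOH, −78 → 0 °C) effects the ketyl–carbonyl pinacol cyclisation to the cis-C1,C10-diol F1. 1,1′-Thiocarbonyldiimidazole (toluene, 80 °C) converts it into the cyclic thionocarbonate F2. Corey–Winter fragmentation (P(OMe)3, 110 °C) then gives 17 by syn elimination, with the olefin again fixed at C1=C10.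

**Step 8.** The equilibration may discriminate poorly between the C5 epimers. C9 carries two groups of similar size, so only the equatorial preference of the C8 methyl separates the two chairs, and that preference is eroded by gauche contacts with both C9 substituents. Separation and recycling would then be laborious.
Fallback, from 11 and 12 back to 14: control is moved from thermodynamics to the reagent. The copper-catalysed addition is run with Me3SiCl present and the enolate is isolated as the silyl enol ether F3. F3 is protonated under catalyst control (a BINOL-derived N-triflyl thiophosphoramide, 1–5 mol %, phenol as the stoichiometric proton source, toluene). The catalyst antipode that delivers the proton to the C5 face syn to the C9 methyl is chosen, and the ketone is not exposed to base afterwards.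

**Step 11.** The methyl may enter from the axial face of the enolate instead of the equatorial one. C10 is trigonal, so only one syn-axial hydrogen (on C2) shields that face, unlike decalins with an angular substituent.
Fallback, from 17 back to 18: the two C4 carbons exchange roles, so an axial preference of the electrophile gives the required configuration.
- The enolate is trapped with monomeric formaldehyde to give the hydroxymethyl ester F4 (CH2OH axial, ester equatorial).
- Silylation (t-BuMe2SiCl, imidazole) gives the silyl ether F5.
- LiAlH4 reduces the equatorial ester to the carbinol F6.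
- The mesylate F7 is reduced with LiEt3BH to the equatorial methyl compound F8.
- n-Bu4NF frees the axial carbinol F9.
- Oxidation through the aldehyde F10 (Dess–Martin periodinane) to the acid F11 (NaClO2, NaH2PO4, 2-methylbut-2-ene) and esterification (Me3SiCHN2, MeOH) give 18.

**Step 13.** Olefination of a methyl ketone with a stabilised phosphonate may give low E/Z selectivity, because the two ketone substituents (methyl and a primary chain) differ little in size.
Fallback, from 19 back to 22 (bypassing 21): the ketone is converted (LiN(i-Pr)2; ClP(O)(OEt)2) into the enol phosphate F12, which is eliminated with LiN(i-Pr)2 to the terminal alkyne F13. Negishi carboalumination (Me3Al, (C5H5)2ZrCl2 cat.) followed by paraformaldehyde adds methyl and hydroxymethyl syn across the alkyne and gives the (E)-allylic alcohol 22.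

**Step 14.** The hydride may not discriminate fully between the two esters (partial reduction of the C4 ester), or some conjugate reduction may occur, since the selectivity rests only on steric hindrance at low temperature.
Fallback, from 21 back to 22: the esters are told apart by hydrolysis instead. LiOH (THF/H2O, 25 °C) cleaves only the unhindered conjugated ester to the acid F14; the axial tertiary ester resists. ClCO2Et/Et3N gives the mixed anhydride F15, and NaBH4 (THF/H2O, 0 °C) reduces it to 22.

## Further compounds

F1 | step 10 | cis-C1,C10-diol from pinacol cyclisation of 16 (C4 epimers) | COC(=O)C1CCC(O)C2(O)[C@H]1CC[C@@H](C)[C@]2(C)CCC3(C)OCCO3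
F2 | step 10 | cyclic C1,C10-thionocarbonate of F1 | COC(=O)C1CCC2OC(=S)OC23[C@H]1CC[C@@H](C)[C@]3(C)CCC4(C)OCCO4
F3 | step 8 | trimethylsilyl enol ether (C10=C5) of keto ester 13 | COC(=O)C(CCC=C)C1=C(O[Si](C)(C)C)[C@@](C)(CCC2(C)OCCO2)[C@H](C)CC1
F4 | step 11 | C4 hydroxymethyl ester (CH2OH axial) | COC(=O)[C@]1(CO)CCC=C2[C@H]1CC[C@@H](C)[C@]2(C)CCC3(C)OCCO3
F5 | step 11 | tert-butyldimethylsilyl ether of F4 | COC(=O)[C@]1(CO[Si](C)(C)C(C)(C)C)CCC=C2[C@H]1CC[C@@H](C)[C@]2(C)CCC3(C)OCCO3
F6 | step 11 | equatorial carbinol from reduction of F5 | OC[C@]1(CO[Si](C)(C)C(C)(C)C)CCC=C2[C@H]1CC[C@@H](C)[C@]2(C)CCC3(C)OCCO3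
F7 | step 11 | methanesulfonate of F6 | CS(=O)(=O)OC[C@]1(CO[Si](C)(C)C(C)(C)C)CCC=C2[C@H]1CC[C@@H](C)[C@]2(C)CCC3(C)OCCO3
F8 | step 11 | C4 equatorial methyl silyl ether | C[C@]1(CO[Si](C)(C)C(C)(C)C)CCC=C2[C@H]1CC[C@@H](C)[C@]2(C)CCC3(C)OCCO3
F9 | step 11 | C4 axial carbinol | C[C@]1(CO)CCC=C2[C@H]1CC[C@@H](C)[C@]2(C)CCC3(C)OCCO3
F10 | step 11 | C4 axial aldehyde | C[C@]1(C=O)CCC=C2[C@H]1CC[C@@H](C)[C@]2(C)CCC3(C)OCCO3
F11 | step 11 | C4 axial carboxylic acid | C[C@]1(C(=O)O)CCC=C2[C@H]1CC[C@@H](C)[C@]2(C)CCC3(C)OCCO3
F12 | step 13 | diethyl enol phosphate of ketone 19 | COC(=O)[C@@]1(C)CCC=C2[C@H]1CC[C@@H](C)[C@]2(C)CCC(=C)OP(=O)(OCC)OCC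
F13 | step 13 | terminal alkyne (but-3-yn-1-yl chain on C9) | COC(=O)[C@@]1(C)CCC=C2[C@H]1CC[C@@H](C)[C@]2(C)CCC#C
F14 | step 14 | (E)-enoic acid from selective hydrolysis of 21 | COC(=O)[C@@]1(C)CCC=C2[C@H]1CC[C@@H](C)[C@]2(C)CC/C(C)=C/C(=O)O
F15 | step 14 | ethyl carbonic mixed anhydride of F14 | COC(=O)[C@@]1(C)CCC=C2[C@H]1CC[C@@H](C)[C@]2(C)CC/C(C)=C/C(=O)OC(=O)OCC
A1 | alternative 1 | bicyclic C2 tert-butyldimethylsilyl enol ether (trans-fused, C10–H) | COC(=O)[C@@]1(C)CC(O[Si](C)(C)C(C)(C)C)=C[C@H]2[C@H]1CC[C@@H](C)[C@]2(C)CCC3(C)OCCO3
A2 | alternative 1 | open-chain triene with (Z)-2-methyl enoate and 2-silyloxy diene | COC(=O)/C(C)=C\CC[C@@H](C)[C@](C)(CCC1(C)OCCO1)/C=C/C(=C)O[Si](C)(C)C(C)(C)C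
A3 | alternative 2 | ring-B aldehyde with C9 quaternary centre, C8 methyl and C10 silyl ether | O=C[C@]1(C)[C@H](O[Si](C)(C)C)C=CC[C@H]1C
A4 | alternative 2 | (E)-2-methylbut-2-enal | C/C=C(\C)C=O
A5 | alternative 2 | (E)-1-(trimethylsilyloxy)buta-1,3-diene | C=C/C=C/O[Si](C)(C)C
A6 | alternative 3 | bicyclic C4 acid with C1=C10 olefin and ketal-protected chain | OC(=O)[C@@]1(C)CCC=C2[C@H]1CC[C@@H](C)[C@]2(C)CCC3(C)OCCO3
A7 | alternative 3 | δ-lactone with ring-B cyclohexenyl unit on the carbinol carbon C1 (C1 and C4 not defined) | CC1CCC(OC1=O)C2=CCC[C@@H](C)[C@]2(C)CCC3(C)OCCO3
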